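**Retrosynthetic overview**
1. Target 31 ← global hydrogenolysis of its eicosa-O-benzyl ether 30.
2. 30 ← four Cu-catalysed diaryl ether couplings of a hindered phenol oxygen with an unhindered aryl bromide, grown from ring H towards ring A: ring-H phenol 22, then three copies of the B–C "dimer" bromide 18 (MOM removal after each), then ring-A bromide 29.
3. Dimer 18 ← new aryne O–B insertion/oxidation: the pinacol borate of 4-bromo-2,6-bis(benzyloxy)phenol 13 plus 3,4,5-tris(benzyloxy)benzyne, giving the hindered B2–O–C1 ether and the neighbouring B1–OH in one step.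
4. Aryne precursor 8 ← 3,4,5-trihydroxybenzaldehyde (benzylation, Baeyer–Villiger, bromination, retro-Brook/triflation); phenols 13 and 22 ← ortho-lithiation/borylation/oxidation of resorcinol and phloroglucinol benzyl ethers.
5. No ring is built; all eight benzene rings are bought and joined in the order C–B (inside the dimer, same for E–D and G–F), H–G, F–E, D–C, B–A.

Assumption: the target has no stereocentre and no resolvable axis, so it is achiral and the route only has to deliver the constitution of the SMILES.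
Ring letters: A = 3,5-dihydroxyphenyl end, H = 2,4,6-trihydroxyphenoxy end. Linkages are A5–O–B1, B2–O–C1, C4–O–D1, D2–O–E1, E4–O–F1, F2–O–G1, G4–O–H1. Rings B, D, F carry OH at 4,5,6; rings C, E, G carry OH at 2,6. Bn = benzyl, MOM = methoxymethyl.

**Route**

Step 1
Reactants: 1 3,4,5-trihydroxybenzaldehyde
Product: 2 3,4,5-tris(benzyloxy)benzaldehyde
Conditions: BnBr (3.5 equiv), K2CO3, DMF, 60 °C
Reagents that add atoms: benzyl bromide BrCc1ccccc1
Why: Williamson ether synthesis on three acidic phenols with a reactive benzylic halide is routine.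

Step 2
Reactants: 2 3,4,5-tris(benzyloxy)benzaldehyde
Product: 4 3,4,5-tris(benzyloxy)phenol, via aryl formate 3 (not isolated)
Conditions: mCPBA, CH2Cl2, 0 °C to rt; then K2CO3 (cat.), MeOH, rt
Reagents that add atoms: m-chloroperbenzoic acid OOC(=O)c1cccc(Cl)c1
Why: Baeyer–Villiger (Dakin-type) oxidation with aryl migration is favoured by the para-alkoxy group, and the formate is methanolysed in the same pot.

Step 3
Reactants: 4 3,4,5-tris(benzyloxy)phenol
Product: 5 2-bromo-3,4,5-tris(benzyloxy)phenol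
Conditions: NBS (1.0 equiv), CH2Cl2, −78 to 0 °C
Reagents that add atoms: N-bromosuccinimide O=C1CCC(=O)N1Br
Why: Electrophilic aromatic bromination can only hit the two equivalent ring C–H positions ortho to OH, so one equivalent at low temperature gives the monobromide.

Step 4
Reactants: 5 2-bromo-3,4,5-tris(benzyloxy)phenol
Product: 8 3,4,5-tris(benzyloxy)-2-(trimethylsilyl)phenyl triflate, via silyl ether 6 (not isolated), via lithium silylphenoxide 7 (not isolated)
Conditions: HMDS, THF, 65 °C, evaporate; n-BuLi, THF, −100 to −78 °C; Tf2O, −78 °C to rt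
Reagents that add atoms: hexamethyldisilazane C[Si](C)(C)N[Si](C)(C)C; triflic anhydride O=S(=O)(OS(=O)(=O)C(F)(F)F)C(F)(F)F; n-butyllithium [Li]CCCC (lithium only in intermediate 7)
Why: Br–Li exchange at −100 °C outruns benzylic deprotonation, the 1,3-retro-Brook shift moves silicon from O to C, and O-triflation gives the standard o-silylaryl triflate aryne precursor.

Step 5
Reactants: 9 1,3-bis(benzyloxy)benzene
Product: 12 2,6-bis(benzyloxy)phenol, via aryllithium 10 (not isolated), via dimethyl boronate 11 (not isolated)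
Conditions: n-BuLi, THF, 0 °C to rt; B(OMe)3, −78 °C to rt; AcOH, 30% H2O2, 0 °C to rt
Reagents that add atoms: hydrogen peroxide OO; n-butyllithium [Li]CCCC (lithium only in 10); trimethyl borate COB(OC)OC (boron only in 11)
Why: Directed ortho-metalation occurs at the doubly activated C-2 between the two ether oxygens, and borylation/oxidation turns C–Li into C–OH at that position.

Step 6
Reactants: 12 2,6-bis(benzyloxy)phenol
Product: 13 4-bromo-2,6-bis(benzyloxy)phenol
Conditions: NBS (1.0 equiv), NaH (cat.), CHCl3–MeOH, −45 °C to rt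
Reagents that add atoms: N-bromosuccinimide O=C1CCC(=O)N1Br
Why: Electrophilic bromination under phenoxide-type conditions goes para to the free OH, as it does for 2,6-dimethoxyphenol.

Step 7
Reactants: 13 4-bromo-2,6-bis(benzyloxy)phenol; 8 3,4,5-tris(benzyloxy)-2-(trimethylsilyl)phenyl triflate
Product: 17 2,3,4-tris(benzyloxy)-6-[4-bromo-2,6-bis(benzyloxy)phenoxy]phenol, via aryl pinacol borate 14 (not isolated), via aryne 15 (not isolated), via arylboronate 16 (not isolated)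
Conditions: 13, HBpin (1.05 equiv), THF, 50 °C (H2 evolution); then 8 (1.3 equiv), CsF (3 equiv), 18-crown-6, THF, 0 °C to rt; then 30% H2O2, aq. NaOH, 0 °C
Reagents that add atoms: hydrogen peroxide OO; pinacolborane CC1(C)OBOC1(C)C (boron only in intermediates 14 and 16)
Why: Proposed new method: fluoride-triggered formal insertion of a 3-alkoxyaryne into the O–B bond of an aryl pinacol borate (aryloxyboration) followed by C–B oxidation; fluoride unmasks aryne 15 from 8 and opens borate 14 to its aryloxide, which attacks the aryne carbon remote from the 3-OBn group (aryne distortion model, reinforced by sterics), and the resulting aryl anion, flanked and stabilised by OBn and OAr, is captured by another molecule of 14 or by F–Bpin to give 16 and regenerate aryloxide, with no O–H in the medium to protonate it; H2O2 then converts C–B into C–OH at the same carbon; closest known reaction types are fluoride-mediated O-arylation of phenols with o-silylaryl triflates and aryne σ-insertion into heteroatom–metalloid bonds such as N–Si and S–Sn.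

Step 8
Reactants: 17 2,3,4-tris(benzyloxy)-6-[4-bromo-2,6-bis(benzyloxy)phenoxy]phenol
Product: 18 1,2,3-tris(benzyloxy)-5-[4-bromo-2,6-bis(benzyloxy)phenoxy]-4-(methoxymethoxy)benzene
Conditions: NaH, MOMCl, DMF, 0 °C to rt
Reagents that add atoms: chloromethyl methyl ether COCCl
Why: O-alkylation of the sodium phenoxide with the small, very reactive MOMCl tolerates the flanking groups and masks the nucleophile so that 18 cannot self-condense later.

Step 9
Reactants: 19 1,3,5-tris(benzyloxy)benzene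
Product: 22 2,4,6-tris(benzyloxy)phenol, via aryllithium 20 (not isolated), via dimethyl boronate 21 (not isolated)
Conditions: n-BuLi, THF, 0 °C to rt; B(OMe)3, −78 °C to rt; AcOH, 30% H2O2, 0 °C to rt
Reagents that add atoms: hydrogen peroxide OO; n-butyllithium [Li]CCCC (lithium only in 20); trimethyl borate COB(OC)OC (boron only in 21)
Why: Directed ortho-metalation between two ether oxygens (all three ring C–H are equivalent) followed by borylation/oxidation gives the phenol.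

Step 10
Reactants: 22 2,4,6-tris(benzyloxy)phenol; 18 1,2,3-tris(benzyloxy)-5-[4-bromo-2,6-bis(benzyloxy)phenoxy]-4-(methoxymethoxy)benzene
Product: 23 1-(methoxymethoxy)-2,3,4-tris(benzyloxy)-6-{2,6-bis(benzyloxy)-4-[2,4,6-tris(benzyloxy)phenoxy]phenoxy}benzene (F–G–H trimer MOM ether)
Conditions: CuI (20 mol%), picolinic acid (40 mol%), K3PO4, DMSO, 105 °C, argon
Reagents that add atoms: none
Why: Ullmann-type C–O coupling with the Cu/picolinate system suits 2,6-disubstituted phenols, and the C–Br of 18 has two ortho hydrogens and is the only halide present.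

Step 11
Reactants: 23 F–G–H trimer MOM ether
Product: 24 2,3,4-tris(benzyloxy)-6-{2,6-bis(benzyloxy)-4-[2,4,6-tris(benzyloxy)phenoxy]phenoxy}phenol (F–G–H trimer phenol)
Conditions: HCl (cat.), MeOH–THF, 50 °C
Reagents that add atoms: none
Why: Acid-catalysed acetal exchange removes MOM while benzyl and diaryl ethers are inert.

Step 12
Reactants: 24 F–G–H trimer phenol; 18 MOM-protected B–C dimer bromide
Product: 25 D–E–F–G–H pentamer MOM ether (24 O-arylated at its phenol oxygen by C-4 of the 2,6-bis(benzyloxy)phenoxy ring of 18)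
Conditions: CuI (20 mol%), picolinic acid (40 mol%), K3PO4, DMSO, 105 °C, argon
Reagents that add atoms: none
Why: Same Ullmann-type C–O coupling as step 10, with the phenol again flanked by one OBn and one aryloxy group.

Step 13
Reactants: 25 D–E–F–G–H pentamer MOM ether
Product: 26 D–E–F–G–H pentamer phenol (free OH at ring D position 1)
Conditions: HCl (cat.), MeOH–THF, 50 °C
Reagents that add atoms: none
Why: Acid-catalysed MOM acetal cleavage as in step 11.

Step 14
Reactants: 26 D–E–F–G–H pentamer phenol; 18 MOM-protected B–C dimer bromide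
Product: 27 B–C–D–E–F–G–H heptamer MOM ether
Conditions: CuI (30 mol%), picolinic acid (60 mol%), K3PO4, DMSO, 110 °C, argon
Reagents that add atoms: none
Why: Third iteration of the Ullmann-type C–O coupling, run with excess 18 to drive the valuable phenol to completion.

Step 15
Reactants: 27 B–C–D–E–F–G–H heptamer MOM ether
Product: 28 B–C–D–E–F–G–H heptamer phenol (free OH at ring B position 1)
Conditions: HCl (cat.), MeOH–THF, 50 °C
Reagents that add atoms: none
Why: Acid-catalysed MOM acetal cleavage as in step 11.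

Step 16
Reactants: 28 heptamer phenol; 29 1-bromo-3,5-bis(benzyloxy)benzene
Product: 30 eicosa-O-benzyl ether of the target (all twenty OH as OBn)
Conditions: CuI (30 mol%), picolinic acid (60 mol%), K3PO4, DMSO, 110 °C, argon, excess 29
Reagents that add atoms: none
Why: Ullmann-type C–O coupling with an unhindered, inexpensive aryl bromide installs ring A last.

Step 17
Reactants: 30 eicosa-O-benzyl ether of the target
Product: 31 CNP0319661.0 (target)
Conditions: H2 (3 bar), Pd(OH)2/C, THF–MeOH (degassed), rt; filter and isolate under argon, Sephadex LH-20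
Reagents that add atoms: none
Why: Pd-catalysed hydrogenolysis cleaves all benzyl aryl ethers, leaves the diaryl ethers intact, and involves no stereocentre.

**Compound list**
1 | 3,4,5-trihydroxybenzaldehyde | O=Cc1cc(O)c(O)c(O)c1 | starting material
2 | 3,4,5-tris(benzyloxy)benzaldehyde | O=Cc1cc(OCc9ccccc9)c(OCc9ccccc9)c(OCc9ccccc9)c1 | intermediate
3 | 3,4,5-tris(benzyloxy)phenyl formate | O=COc1cc(OCc9ccccc9)c(OCc9ccccc9)c(OCc9ccccc9)c1 | intermediate
4 | 3,4,5-tris(benzyloxy)phenol | Oc1cc(OCc9ccccc9)c(OCc9ccccc9)c(OCc9ccccc9)c1 | intermediate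
5 | 2-bromo-3,4,5-tris(benzyloxy)phenol | Oc1cc(OCc9ccccc9)c(OCc9ccccc9)c(OCc9ccccc9)c1Br | intermediate
6 | [2-bromo-3,4,5-tris(benzyloxy)phenoxy]trimethylsilane | C[Si](C)(C)Oc1cc(OCc9ccccc9)c(OCc9ccccc9)c(OCc9ccccc9)c1Br | intermediate
7 | lithium 3,4,5-tris(benzyloxy)-2-(trimethylsilyl)phenoxide | [Li+].[O-]c1cc(OCc9ccccc9)c(OCc9ccccc9)c(OCc9ccccc9)c1[Si](C)(C)C | intermediate
8 | 3,4,5-tris(benzyloxy)-2-(trimethylsilyl)phenyl triflate | FC(F)(F)S(=O)(=O)Oc1cc(OCc9ccccc9)c(OCc9ccccc9)c(OCc9ccccc9)c1[Si](C)(C)C | intermediate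
9 | 1,3-bis(benzyloxy)benzene | c1cc(OCc9ccccc9)cc(OCc9ccccc9)c1 | starting material
10 | [2,6-bis(benzyloxy)phenyl]lithium | [Li]c1c(OCc9ccccc9)cccc1OCc9ccccc9 | intermediate
11 | dimethyl [2,6-bis(benzyloxy)phenyl]boronate | COB(OC)c1c(OCc9ccccc9)cccc1OCc9ccccc9 | intermediate
12 | 2,6-bis(benzyloxy)phenol | Oc1c(OCc9ccccc9)cccc1OCc9ccccc9 | intermediate
13 | 4-bromo-2,6-bis(benzyloxy)phenol | Oc1c(OCc9ccccc9)cc(Br)cc1OCc9ccccc9 | intermediate
14 | 2-[4-bromo-2,6-bis(benzyloxy)phenoxy]-4,4,5,5-tetramethyl-1,3,2-dioxaborolane | CC1(C)OB(Oc2c(OCc9ccccc9)cc(Br)cc2OCc9ccccc9)OC1(C)C | intermediate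
15 | 3,4,5-tris(benzyloxy)benzyne (1,2-didehydro) | C1#CC(OCc9ccccc9)=C(OCc9ccccc9)C(OCc9ccccc9)=C1 | intermediate
16 | 2-{2,3,4-tris(benzyloxy)-6-[4-bromo-2,6-bis(benzyloxy)phenoxy]phenyl}-4,4,5,5-tetramethyl-1,3,2-dioxaborolane | CC1(C)OB(OC1(C)C)c1c(OCc9ccccc9)c(OCc9ccccc9)c(OCc9ccccc9)cc1Oc2c(OCc9ccccc9)cc(Br)cc2OCc9ccccc9 | intermediate
17 | 2,3,4-tris(benzyloxy)-6-[4-bromo-2,6-bis(benzyloxy)phenoxy]phenol (B–C dimer phenol) | Oc1c(OCc9ccccc9)c(OCc9ccccc9)c(OCc9ccccc9)cc1Oc2c(OCc9ccccc9)cc(Br)cc2OCc9ccccc9 | intermediate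
18 | 1,2,3-tris(benzyloxy)-5-[4-bromo-2,6-bis(benzyloxy)phenoxy]-4-(methoxymethoxy)benzene (MOM-protected B–C dimer bromide) | COCOc1c(OCc9ccccc9)c(OCc9ccccc9)c(OCc9ccccc9)cc1Oc2c(OCc9ccccc9)cc(Br)cc2OCc9ccccc9 | intermediate
19 | 1,3,5-tris(benzyloxy)benzene | c1c(OCc9ccccc9)cc(OCc9ccccc9)cc1OCc9ccccc9 | starting material
20 | [2,4,6-tris(benzyloxy)phenyl]lithium | [Li]c1c(OCc9ccccc9)cc(OCc9ccccc9)cc1OCc9ccccc9 | intermediate
21 | dimethyl [2,4,6-tris(benzyloxy)phenyl]boronate | COB(OC)c1c(OCc9ccccc9)cc(OCc9ccccc9)cc1OCc9ccccc9 | intermediate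
22 | 2,4,6-tris(benzyloxy)phenol | Oc1c(OCc9ccccc9)cc(OCc9ccccc9)cc1OCc9ccccc9 | intermediate
23 | F–G–H trimer MOM ether | COCOc1c(OCc9ccccc9)c(OCc9ccccc9)c(OCc9ccccc9)cc1Oc2c(OCc9ccccc9)cc(Oc3c(OCc9ccccc9)cc(OCc9ccccc9)cc3OCc9ccccc9)cc2OCc9ccccc9 | intermediate
24 | F–G–H trimer phenol | Oc1c(OCc9ccccc9)c(OCc9ccccc9)c(OCc9ccccc9)cc1Oc2c(OCc9ccccc9)cc(Oc3c(OCc9ccccc9)cc(OCc9ccccc9)cc3OCc9ccccc9)cc2OCc9ccccc9 | intermediate
25 | D–E–F–G–H pentamer MOM ether | COCOc1c(OCc9ccccc9)c(OCc9ccccc9)c(OCc9ccccc9)cc1Oc2c(OCc9ccccc9)cc(Oc3c(OCc9ccccc9)c(OCc9ccccc9)c(OCc9ccccc9)cc3Oc4c(OCc9ccccc9)cc(Oc5c(OCc9ccccc9)cc(OCc9ccccc9)cc5OCc9ccccc9)cc4OCc9ccccc9)cc2OCc9ccccc9 | intermediate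
26 | D–E–F–G–H pentamer phenol | Oc1c(OCc9ccccc9)c(OCc9ccccc9)c(OCc9ccccc9)cc1Oc2c(OCc9ccccc9)cc(Oc3c(OCc9ccccc9)c(OCc9ccccc9)c(OCc9ccccc9)cc3Oc4c(OCc9ccccc9)cc(Oc5c(OCc9ccccc9)cc(OCc9ccccc9)cc5OCc9ccccc9)cc4OCc9ccccc9)cc2OCc9ccccc9 | intermediate
27 | B–C–D–E–F–G–H heptamer MOM ether | COCOc1c(OCc9ccccc9)c(OCc9ccccc9)c(OCc9ccccc9)cc1Oc2c(OCc9ccccc9)cc(Oc3c(OCc9ccccc9)c(OCc9ccccc9)c(OCc9ccccc9)cc3Oc4c(OCc9ccccc9)cc(Oc5c(OCc9ccccc9)c(OCc9ccccc9)c(OCc9ccccc9)cc5Oc6c(OCc9ccccc9)cc(Oc7c(OCc9ccccc9)cc(OCc9ccccc9)cc7OCc9ccccc9)cc6OCc9ccccc9)cc4OCc9ccccc9)cc2OCc9ccccc9 | intermediate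
28 | B–C–D–E–F–G–H heptamer phenol | Oc1c(OCc9ccccc9)c(OCc9ccccc9)c(OCc9ccccc9)cc1Oc2c(OCc9ccccc9)cc(Oc3c(OCc9ccccc9)c(OCc9ccccc9)c(OCc9ccccc9)cc3Oc4c(OCc9ccccc9)cc(Oc5c(OCc9ccccc9)c(OCc9ccccc9)c(OCc9ccccc9)cc5Oc6c(OCc9ccccc9)cc(Oc7c(OCc9ccccc9)cc(OCc9ccccc9)cc7OCc9ccccc9)cc6OCc9ccccc9)cc4OCc9ccccc9)cc2OCc9ccccc9 | intermediate
29 | 1-bromo-3,5-bis(benzyloxy)benzene | Brc1cc(OCc9ccccc9)cc(OCc9ccccc9)c1 | starting material
30 | eicosa-O-benzyl ether of the target | c9ccccc9COc1cc(OCc9ccccc9)cc(Oc2c(OCc9ccccc9)c(OCc9ccccc9)c(OCc9ccccc9)cc2Oc3c(OCc9ccccc9)cc(Oc4c(OCc9ccccc9)c(OCc9ccccc9)c(OCc9ccccc9)cc4Oc5c(OCc9ccccc9)cc(Oc6c(OCc9ccccc9)c(OCc9ccccc9)c(OCc9ccccc9)cc6Oc7c(OCc9ccccc9)cc(Oc8c(OCc9ccccc9)cc(OCc9ccccc9)cc8OCc9ccccc9)cc7OCc9ccccc9)cc5OCc9ccccc9)cc3OCc9ccccc9)c1 | intermediate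
31 | CNP0319661.0 | Oc1cc(O)cc(Oc2c(Oc3c(O)cc(Oc4c(Oc5c(O)cc(Oc6c(Oc7c(O)cc(Oc8c(O)cc(O)cc8O)cc7O)cc(O)c(O)c6O)cc5O)cc(O)c(O)c4O)cc3O)cc(O)c(O)c2O)c1 | target

**Totals**
Total step count: 17. Longest linear sequence: 14 steps (1, 2, 3, 4, 7, 8, 10, 11, 12, 13, 14, 15, 16, 17).

**Three steps most likely to fail**

Step 7 (the proposed new aryne O–B insertion). Risks are protonation or benzylic quenching of the aryl anion before boron capture, and fluoride being tied up by boron. The fallback uses known chemistry, sets out from 13 (with 8) and comes back at 17. Phenol 13 and triflate 8 are combined under the ordinary fluoride-mediated aryne O-arylation (CsF, MeCN, rt), where the aryl anion is simply protonated, to give 1,2,3-tris(benzyloxy)-5-[4-bromo-2,6-bis(benzyloxy)phenoxy]benzene F1. Vilsmeier–Haack formylation (POCl3, DMF) at either of the two equivalent positions ortho to the aryloxy group on the more electron-rich ring gives 2,3,4-tris(benzyloxy)-6-[4-bromo-2,6-bis(benzyloxy)phenoxy]benzaldehyde F2. Baeyer–Villiger oxidation with mCPBA gives 2,3,4-tris(benzyloxy)-6-[4-bromo-2,6-bis(benzyloxy)phenoxy]phenyl formate F3, which is methanolysed (K2CO3, MeOH) to 17.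

Step 14 (Ullmann coupling of the very hindered pentamer phenol; the same concern applies to steps 10, 12 and 16). The fallback switches to an oxidative Chan–Lam–Evans coupling, sets out from 18 (with 26) and comes back at 27. Miyaura borylation of 18 (B2pin2, Pd(dppf)Cl2, KOAc, dioxane, 90 °C) gives 2-{3,5-bis(benzyloxy)-4-[2-(methoxymethoxy)-3,4,5-tris(benzyloxy)phenoxy]phenyl}-4,4,5,5-tetramethyl-1,3,2-dioxaborolane F4. Periodate cleavage of the pinacol ester (NaIO4, NH4OAc, acetone–water) gives {3,5-bis(benzyloxy)-4-[2-(methoxymethoxy)-3,4,5-tris(benzyloxy)phenoxy]phenyl}boronic acid F5. This is coupled with phenol 26 at room temperature (Cu(OAc)2, pyridine, Et3N, 4 Å sieves, CH2Cl2, air) to give 27.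

Step 17 (twenty hydrogenolyses; partly debenzylated material may precipitate on the catalyst and the pyrogallol-rich product is air-sensitive). The fallback is a non-reductive Lewis-acid debenzylation, sets out from 30 and comes back at 31: BCl3 with pentamethylbenzene as benzyl-cation scavenger, CH2Cl2, −78 °C, then MeOH quench under argon. New compounds on its way: none F0.

**Further compounds**
F1 | step 7 | 1,2,3-tris(benzyloxy)-5-[4-bromo-2,6-bis(benzyloxy)phenoxy]benzene | c1(Oc2c(OCc9ccccc9)cc(Br)cc2OCc9ccccc9)cc(OCc9ccccc9)c(OCc9ccccc9)c(OCc9ccccc9)c1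
F2 | step 7 | 2,3,4-tris(benzyloxy)-6-[4-bromo-2,6-bis(benzyloxy)phenoxy]benzaldehyde | O=Cc1c(OCc9ccccc9)c(OCc9ccccc9)c(OCc9ccccc9)cc1Oc2c(OCc9ccccc9)cc(Br)cc2OCc9ccccc9
F3 | step 7 | 2,3,4-tris(benzyloxy)-6-[4-bromo-2,6-bis(benzyloxy)phenoxy]phenyl formate | O=COc1c(OCc9ccccc9)c(OCc9ccccc9)c(OCc9ccccc9)cc1Oc2c(OCc9ccccc9)cc(Br)cc2OCc9ccccc9
F4 | step 14 | 2-{3,5-bis(benzyloxy)-4-[2-(methoxymethoxy)-3,4,5-tris(benzyloxy)phenoxy]phenyl}-4,4,5,5-tetramethyl-1,3,2-dioxaborolane | COCOc1c(OCc9ccccc9)c(OCc9ccccc9)c(OCc9ccccc9)cc1Oc2c(OCc9ccccc9)cc(B3OC(C)(C)C(C)(C)O3)cc2OCc9ccccc9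
F5 | step 14 | {3,5-bis(benzyloxy)-4-[2-(methoxymethoxy)-3,4,5-tris(benzyloxy)phenoxy]phenyl}boronic acid | COCOc1c(OCc9ccccc9)c(OCc9ccccc9)c(OCc9ccccc9)cc1Oc2c(OCc9ccccc9)cc(B(O)O)cc2OCc9ccccc9
F0 | step 17 | none | none
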